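## Retrosynthetic overview
1. Both rings are opened at once. Cutting C3–C4 (ring B, the 14-membered carbocycle) and O–C3 (ring A, the tetrahydrofuran) gives one acyclic chain with a C3 dimethyl acetal, a C15 silyl ether and a C4 silyl ketene acetal.
2. Forward, one catalytic Lewis acid operation closes ring A first (acetal exchange). It then closes ring B (ketene acetal attacks the cyclic oxocarbenium ion). C3 and C4 are set there under control of C1.
3. C7=C8 comes from cross metathesis of a 2-substituted acrylate with methyl hex-5-enoate. C19 comes from carbonylation of the kinetic enol triflate of a methyl ketone.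
4. C1 (with C15–C17) comes from rhodium-catalysed asymmetric 1,4-addition of an isopropenyl boronate to an enal, followed by Markovnikov hydration.
5. Z-C11=C12 with C7–C14 and C1 comes from mono-ozonolysis of 1,5-dimethylcycloocta-1,5-diene, whose ring-cis alkene is kept.

Positions are given in cembrane numbers: C1 = ring CH bearing C15 (CMe2–O); C3 = O–CH; C4 = CH(CO2Me, C18); C7=C8(CO2Me, C19); C11=C12(CH3, C20).

Assumption: 1 is used as the isomerically pure 1,5-dimethyl isomer, with the 1,6-dimethyl isomer of technical material removed before use.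

## Route

Step 1
Reactants: 1 (1Z,5Z)-1,5-dimethylcycloocta-1,5-diene
Product: 3 (4Z)-4-methyl-8-oxonon-4-enal, via mono-ozonide 2 (not isolated)
Conditions: O3 (0.9 equiv), CH2Cl2, −78 °C; then Me2S, −78 °C to rt
Reagents that add atoms: ozone, [O-][O+]=O
Why: Ozonolysis (Criegee cleavage) with a deficit of ozone cuts only one of the two equivalent trisubstituted alkenes, and the surviving alkene keeps its ring-cis geometry, which is the Z geometry of C11=C12 (C10 and C13 on the same side).

Step 2
Reactants: 3 (4Z)-4-methyl-8-oxonon-4-enal; 4 (triphenylphosphoranylidene)acetaldehyde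
Product: 5 (2E,6Z)-6-methyl-10-oxoundeca-2,6-dienal
Conditions: 4 (1.05 equiv), toluene, 80 °C
Reagents that add atoms: none
Why: Wittig olefination with a stabilised ylide attacks only the aldehyde, leaves the methyl ketone alone and gives the E enal.

Step 3
Reactants: 5 (2E,6Z)-6-methyl-10-oxoundeca-2,6-dienal; 6 isopropenylboronic acid pinacol ester
Product: 7 (3R,6Z)-6-methyl-10-oxo-3-(prop-1-en-2-yl)undec-6-enal
Conditions: [Rh(OH)((S)-BINAP)]2 (3 mol %), dioxane/H2O 10:1, 35 °C
Reagents that add atoms: none
Why: In this Hayashi–Miyaura asymmetric 1,4-addition the alkenylrhodium–BINAP species inserts the E enal on the face left open by the (S)-ligand, which by analogy with E-configured acyclic acceptors gives (R) at C1, and the neutral aqueous medium spares ketone and aldehyde.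

Step 4
Reactants: 7 (3R,6Z)-6-methyl-10-oxo-3-(prop-1-en-2-yl)undec-6-enal
Product: 8 (5Z,9R)-11,11-dimethoxy-6-methyl-9-(prop-1-en-2-yl)undec-5-en-2-one
Conditions: HC(OMe)3 (1.2 equiv), MeOH, PPTS (5 mol %), 0 °C
Reagents that add atoms: trimethyl orthoformate, COC(OC)OC
Why: Acid-catalysed acetalisation with an orthoester as water scavenger is much faster for the aldehyde than for the ketone, so C3 is masked selectively, and C1 is not enolisable and stays untouched.

Step 5
Reactants: 8 (5Z,9R)-11,11-dimethoxy-6-methyl-9-(prop-1-en-2-yl)undec-5-en-2-one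
Product: 9 (5Z,9R)-9-(2-hydroxypropan-2-yl)-11,11-dimethoxy-6-methylundec-5-en-2-one
Conditions: Mn(dpm)3 (5 mol %), PhSiH3 (1.5 equiv), O2 (1 atm), iPrOH/CH2Cl2, 0 °C; chromatography on Et3N-washed silica
Reagents that add atoms: dioxygen, O=O
Why: Mukaiyama hydration (metal-hydride hydrogen atom transfer, capture of the tertiary radical by O2, reduction) is Markovnikov and faster for the 1,1-disubstituted alkene than for the hindered trisubstituted C11=C12, and the neutral medium keeps the hydroxy acetal open.

Step 6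
Reactants: 9 (5Z,9R)-9-(2-hydroxypropan-2-yl)-11,11-dimethoxy-6-methylundec-5-en-2-one
Product: 11 (5Z,9R)-9-(2-hydroxypropan-2-yl)-11,11-dimethoxy-6-methylundeca-1,5-dien-2-yl trifluoromethanesulfonate, via dipotassium enolate alkoxide 10 (not isolated)
Conditions: KHMDS (2.2 equiv), THF, −78 °C; then PhNTf2 (1.05 equiv), −78 to 0 °C; H2O
Reagents that add atoms: N-phenylbis(trifluoromethanesulfonimide), O=S(=O)(N(c1ccccc1)S(=O)(=O)C(F)(F)F)C(F)(F)F
Why: Kinetic deprotonation takes the methyl side of the ketone and O-sulfonylation of the enolate gives the terminal enol triflate, while the hindered tertiary alkoxide does not compete for the single equivalent of triflimide.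

Step 7
Reactants: 11 (5Z,9R)-9-(2-hydroxypropan-2-yl)-11,11-dimethoxy-6-methylundeca-1,5-dien-2-yl trifluoromethanesulfonate
Product: 12 methyl (5Z,9R)-9-(2-hydroxypropan-2-yl)-11,11-dimethoxy-6-methyl-2-methylideneundec-5-enoate
Conditions: Pd(OAc)2 (5 mol %), PPh3 (10 mol %), Et3N (2 equiv), CO (1 atm), MeOH/DMF 1:2, rt
Reagents that add atoms: carbon monoxide, [C-]#[O+]; methanol, CO
Why: Palladium-catalysed methoxycarbonylation of an enol triflate (oxidative addition, CO insertion, methanolysis) installs C19 as the methyl ester under weakly basic conditions that leave the hydroxy acetal intact.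

Step 8
Reactants: 12 methyl (5Z,9R)-9-(2-hydroxypropan-2-yl)-11,11-dimethoxy-6-methyl-2-methylideneundec-5-enoate; 13 methyl hex-5-enoate
Product: 14 dimethyl (2E)-2-[(3Z,7R)-7-(2-hydroxypropan-2-yl)-9,9-dimethoxy-4-methylnon-3-en-1-yl]hept-2-enedioate
Conditions: 13 (4 equiv), second-generation Hoveyda–Grubbs catalyst (5 mol %), CH2Cl2, 40 °C
Reagents that add atoms: none
Why: Olefin cross metathesis between a 2-substituted acrylate that does not homodimerise and an excess of a terminal alkene gives the trisubstituted enoate as the thermodynamic E isomer (ester trans to C6), and C11=C12 is too hindered to take part.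

Step 9
Reactants: 14 dimethyl (2E)-2-[(3Z,7R)-7-(2-hydroxypropan-2-yl)-9,9-dimethoxy-4-methylnon-3-en-1-yl]hept-2-enedioate
Product: 15 methyl (2E,6E)-2-[(3Z,7R)-9,9-dimethoxy-4-methyl-7-{2-[(trimethylsilyl)oxy]propan-2-yl}non-3-en-1-yl]-7-methoxy-7-[(trimethylsilyl)oxy]hepta-2,6-dienoate
Conditions: TMSCl (4 equiv), then commercial LDA solution (2.3 equiv), THF, −78 to 0 °C; pentane, filtration under argon, used crude
Reagents that add atoms: chlorotrimethylsilane, C[Si](C)(C)Cl
Why: Ireland-type kinetic enolisation with in situ silylation deprotonates the saturated ester at C4 much faster than the γ-position of the 2-alkyl enoate (which needs HMPA), gives the E silyl ketene acetal and silylates the C15 alkoxide in the same flask.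

Step 10
Reactants: 15 methyl (2E,6E)-2-[(3Z,7R)-9,9-dimethoxy-4-methyl-7-{2-[(trimethylsilyl)oxy]propan-2-yl}non-3-en-1-yl]-7-methoxy-7-[(trimethylsilyl)oxy]hepta-2,6-dienoate
Product: 18 dimethyl (1R,3S,4S,7E,11Z)-3,15-epoxycembra-7,11-diene-18,19-dioate (CNP0164914.1), via cyclic methyl acetal 16 (not isolated), via oxocarbenium triflate 17 (not isolated)
Conditions: TMSOTf (0.3 equiv), 2,6-di-tert-butyl-4-methylpyridine (0.4 equiv), CH2Cl2, 15 added over 12 h (final 1 mM), −78 to −40 °C; aq NaHCO3
Reagents that add atoms: none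
Why: Proposed new method: TMSOTf ionises the dimethyl acetal and the C15 silyl ether captures the open oxocarbenium ion in a fast five-membered closure (Noyori-type transacetalisation, ring A, 16); a second ionisation gives the cyclic ion 17, and the tethered silyl ketene acetal, by many orders of magnitude the best π-nucleophile present (far above C11=C12), closes ring B through C3–C4 at high dilution with TMSOTf regenerated; C3 is set by attack on the inside face of the envelope whose flap carbon C1 holds its chain pseudoequatorial, which gives the 1,3-trans (3S) ether; C4 is set in an open transition state with H4 over the ring and C5 turned to the C2 edge, the orientation from which the tether reaches C14 on the other face without crossing the gem-dimethyl group, which gives the 3,4-anti (4S) ester; the closest known reactions are the Mukaiyama aldol-type addition of silyl ketene acetals to acetals, C-glycosidation of five-membered lactol derivatives and oxocarbenium (Prins, Sakurai) macrocyclisations.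

## Compound list
1 | (1Z,5Z)-1,5-dimethylcycloocta-1,5-diene | C/C1=C/CC/C(C)=C\CC1 | starting material
2 | mono-ozonide (1,2,4-trioxolane) of 1 | CC12CC/C=C(/C)CCC(O1)OO2 | intermediate (not isolated)
3 | (4Z)-4-methyl-8-oxonon-4-enal | O=CCC/C(C)=C\CCC(C)=O | intermediate
4 | (triphenylphosphoranylidene)acetaldehyde | O=CC=P(c1ccccc1)(c1ccccc1)c1ccccc1 | starting material
5 | (2E,6Z)-6-methyl-10-oxoundeca-2,6-dienal | O=C/C=C/CC/C(C)=C\CCC(C)=O | intermediate
6 | isopropenylboronic acid pinacol ester | CC(=C)B1OC(C)(C)C(C)(C)O1 | starting material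
7 | (3R,6Z)-6-methyl-10-oxo-3-(prop-1-en-2-yl)undec-6-enal | O=CC[C@@H](CC/C(C)=C\CCC(C)=O)C(C)=C | intermediate
8 | (5Z,9R)-11,11-dimethoxy-6-methyl-9-(prop-1-en-2-yl)undec-5-en-2-one | COC(OC)C[C@@H](CC/C(C)=C\CCC(C)=O)C(C)=C | intermediate
9 | (5Z,9R)-9-(2-hydroxypropan-2-yl)-11,11-dimethoxy-6-methylundec-5-en-2-one | COC(OC)C[C@@H](CC/C(C)=C\CCC(C)=O)C(C)(C)O | intermediate
10 | dipotassium salt of 9 (terminal enolate and tertiary alkoxide) | COC(OC)C[C@@H](CC/C(C)=C\CCC(=C)[O-])C(C)(C)[O-].[K+].[K+] | intermediate (not isolated)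
11 | (5Z,9R)-9-(2-hydroxypropan-2-yl)-11,11-dimethoxy-6-methylundeca-1,5-dien-2-yl trifluoromethanesulfonate | COC(OC)C[C@@H](CC/C(C)=C\CCC(=C)OS(=O)(=O)C(F)(F)F)C(C)(C)O | intermediate
12 | methyl (5Z,9R)-9-(2-hydroxypropan-2-yl)-11,11-dimethoxy-6-methyl-2-methylideneundec-5-enoate | COC(OC)C[C@@H](CC/C(C)=C\CCC(=C)C(=O)OC)C(C)(C)O | intermediate
13 | methyl hex-5-enoate | C=CCCCC(=O)OC | starting material
14 | dimethyl (2E)-2-[(3Z,7R)-7-(2-hydroxypropan-2-yl)-9,9-dimethoxy-4-methylnon-3-en-1-yl]hept-2-enedioate | COC(=O)CCC/C=C(C(=O)OC)\CC/C=C(C)\CC[C@H](CC(OC)OC)C(C)(C)O | intermediate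
15 | bis-silylated 14: E methyl trimethylsilyl ketene acetal at C4=C18, OTMS at C15, dimethyl acetal at C3 | CO/C(O[Si](C)(C)C)=C\CC/C=C(C(=O)OC)\CC/C=C(C)\CC[C@H](CC(OC)OC)C(C)(C)O[Si](C)(C)C | intermediate
16 | cyclic methyl acetal (5-methoxy-2,2-dimethyloxolane, both anomers) still carrying the ketene acetal | CO/C(O[Si](C)(C)C)=C\CC/C=C(C(=O)OC)\CC/C=C(C)\CC[C@@H]1CC(OC)OC1(C)C | intermediate (not isolated)
17 | five-membered oxocarbenium triflate (C3=O+) still carrying the ketene acetal | CO/C(O[Si](C)(C)C)=C\CC/C=C(C(=O)OC)\CC/C=C(C)\CC[C@@H]1CC=[O+]C1(C)C.[O-]S(=O)(=O)C(F)(F)F | intermediate (not isolated)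
18 | dimethyl (1R,3S,4S,7E,11Z)-3,15-epoxycembra-7,11-diene-18,19-dioate (CNP0164914.1) | COC(=O)/C1=C/CC[C@H](C(=O)OC)[C@@H]2C[C@@H](CC/C(C)=C\CC1)C(C)(C)O2 | target

## Step count and risks
Total steps: 10. Longest linear sequence: 10 (1 to 18).

**Step 10 (double ring closure).** The ketene acetal may be protodesilylated before ring B closes, oligomers may form, and the C4 selectivity rests only on the tether argument.
- The fallback closes the rings one after the other and lets an auxiliary set C4. It sets out from 12.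
- PPTS in MeOH closes the hydroxy acetal to the cyclic methyl acetal F1.
- (4R)-4-Benzyl-1,3-thiazolidine-2-thione is acylated with hex-5-enoyl chloride (Et3N, CH2Cl2) to the hexenoyl thioimide F2.
- The chlorotitanium enolate of F2 (TiCl4, iPr2NEt, CH2Cl2, −78 to −40 °C) is added to F1 activated with SnCl4. The auxiliary shields one enolate face and inside attack fixes C3, which gives the 1,3-trans, 3,4-anti thioimide adduct F3.
- DMAP in MeOH displaces the auxiliary and gives the diene diester F4.
- Ring-closing metathesis of F4 (second-generation Hoveyda–Grubbs catalyst, toluene, 1 mM, 80 °C) forms C7=C8 and comes back to the route at 18.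

**Step 3 (asymmetric isopropenyl addition to an aliphatic enal).** 1,2-Addition and a modest enantiomeric excess are the dangers.
- The fallback is an auxiliary-controlled cuprate addition. It sets out from 3.
- A Masamune–Roush Horner–Wadsworth–Emmons reaction (LiCl, iPr2NEt, MeCN) with diethyl {2-oxo-2-[(4S)-2-oxo-4-phenyl-1,3-oxazolidin-3-yl]ethyl}phosphonate gives the E N-enoyl oxazolidinone F5.
- Isopropenylmagnesium bromide with CuBr·SMe2 (THF/Me2S, −78 °C) adds to the chelated s-cis conformer on the face away from the phenyl group. This gives the conjugate adduct F6 with (R) at C1, and the ketone is not touched at this temperature.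
- EtSH/n-BuLi (THF, 0 °C) exchanges the auxiliary for the ethyl thioester F7.
- Fukuyama reduction (Et3SiH, Pd/C, acetone, rt) comes back to the route at 7.

**Step 9 (selective enolisation of the saturated ester).** γ-Deprotonation of the enoate would give a silyl dienol ether, and crude 15 cannot be purified.
- The fallback replaces strong-base enolisation by soft enolisation of a thioester. It sets out from 12.
- Hex-5-enoyl chloride and EtSH (Et3N, CH2Cl2) give S-ethyl hex-5-enethioate F8.
- Cross metathesis of 12 with F8 (second-generation Hoveyda–Grubbs catalyst, CH2Cl2, 40 °C) gives the thioester acetal F9.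
- TMSOTf (4 equiv) and iPr2NEt (3 equiv) in CH2Cl2 at 1 mM silylate the alcohol, enolise only the thioester and trigger the same two ring closures, which gives the macrocyclic thioester F10.
- NaOMe (0.2 equiv) in MeOH at 0 °C exchanges the thioester for the methyl ester and comes back to the route at 18.

## Further compounds
F1 | step 10 | methyl (5Z)-8-[(3R)-5-methoxy-2,2-dimethyloxolan-3-yl]-6-methyl-2-methylideneoct-5-enoate (both anomers) | COC1C[C@@H](CC/C(C)=C\CCC(=C)C(=O)OC)C(C)(C)O1
F2 | step 10 | (4R)-4-benzyl-3-(hex-5-enoyl)-1,3-thiazolidine-2-thione | C=CCCCC(=O)N1[C@H](Cc2ccccc2)CSC1=S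
F3 | step 10 | (4R)-4-benzyl-3-{(2S)-2-[(2S,4R)-4-[(3Z)-7-(methoxycarbonyl)-3-methylocta-3,7-dien-1-yl]-5,5-dimethyloxolan-2-yl]hex-5-enoyl}-1,3-thiazolidine-2-thione | C=CCC[C@H](C(=O)N1[C@H](Cc2ccccc2)CSC1=S)[C@@H]1C[C@@H](CC/C(C)=C\CCC(=C)C(=O)OC)C(C)(C)O1
F4 | step 10 | methyl (2S)-2-[(2S,4R)-4-[(3Z)-7-(methoxycarbonyl)-3-methylocta-3,7-dien-1-yl]-5,5-dimethyloxolan-2-yl]hex-5-enoate | C=CCC[C@H](C(=O)OC)[C@@H]1C[C@@H](CC/C(C)=C\CCC(=C)C(=O)OC)C(C)(C)O1
F5 | step 3 | (4S)-3-[(2E,6Z)-6-methyl-10-oxoundeca-2,6-dienoyl]-4-phenyl-1,3-oxazolidin-2-one | O=C(/C=C/CC/C(C)=C\CCC(C)=O)N1[C@@H](c2ccccc2)COC1=O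
F6 | step 3 | (4S)-3-[(3R,6Z)-6-methyl-10-oxo-3-(prop-1-en-2-yl)undec-6-enoyl]-4-phenyl-1,3-oxazolidin-2-one | O=C(C[C@@H](CC/C(C)=C\CCC(C)=O)C(C)=C)N1[C@@H](c2ccccc2)COC1=O
F7 | step 3 | S-ethyl (3R,6Z)-6-methyl-10-oxo-3-(prop-1-en-2-yl)undec-6-enethioate | CCSC(=O)C[C@@H](CC/C(C)=C\CCC(C)=O)C(C)=C
F8 | step 9 | S-ethyl hex-5-enethioate | C=CCCCC(=O)SCC
F9 | step 9 | methyl (2E)-7-(ethylsulfanyl)-2-[(3Z,7R)-7-(2-hydroxypropan-2-yl)-9,9-dimethoxy-4-methylnon-3-en-1-yl]-7-oxohept-2-enoate | CCSC(=O)CCC/C=C(C(=O)OC)\CC/C=C(C)\CC[C@H](CC(OC)OC)C(C)(C)O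
F10 | step 9 | 18-(S-ethyl thioester) analogue of 18, (1R,3S,4S,7E,11Z) | COC(=O)/C1=C/CC[C@H](C(=O)SCC)[C@@H]2C[C@@H](CC/C(C)=C\CC1)C(C)(C)O2
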